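**Retrosynthetic overview**

1. Locants used in the text: C1 = C(OCOAr)(i-Pr); C2, C3 = ring CH2; C4 = C(CH3) at the ring fusion; C5 = CH2; C6/C7 = oxirane CH/C(CH3); C8 = CH2; C9 = CHOH; C10 = ring-fusion CH.
2. End game: target ⇒ debenzylation ⇒ C9–OH-directed epoxidation of C6=C7 ⇒ aroylation of the C1 alkoxide ⇒ i-Pr addition to the C1 ketone (anti to the C4 methyl) ⇒ trans-fused bicyclic ketone.
3. Five-membered ring C1–C2–C3–C4–C10, closed last, disconnected at C1–C2: Rh-catalysed intramolecular hydroacylation of a cycloheptene carbaldehyde (C1 = CHO on C10) with a vinyl group (C2=C3) on C4.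
4. Enabling feature: in this ring only C1 is oxidised and it hangs on the fusion CH (C10), while C2–C3 is a bare two-carbon bridge ending at the quaternary C4 (no allylic H). This is a 4-pentenal retron, and since neither fusion atom takes part in the bond formation, the trans C4/C10 relation made earlier is kept.
5. Seven-membered ring first, by RCM at C6=C7 of a triene whose C9/C10/C4 triad comes from a chelated dianionic Ireland–Claisen rearrangement (C10–C4 bond) of the (E)-allyl ester of an (S)-β-hydroxy acid made from ethyl (R)-4-chloro-3-hydroxybutanoate.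

Key step: step 10

Remark: names in the compound list use IUPAC locants. The oxirane is treated as the oxidised form of the C6=C7 bond and is added only after the tertiary ester is in place, because a free C1 alkoxide facing the epoxide could open it across the ring.

**Route**

Step 1
Reactants: 1 pent-1-en-4-yne
Product: 4 (2E)-3-methylhexa-2,5-dien-1-ol, via alkenyldimethylalane 2 (not isolated), via lithium alkenylalanate 3 (not isolated)
Conditions: Me3Al (2.0 equiv), Cp2ZrCl2 (0.2 equiv), CH2Cl2, 0 → 23 °C; then n-BuLi, (CH2O)n, THF, −78 → 23 °C; H2O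
Reagents that add atoms: trimethylaluminium, C[Al](C)C; paraformaldehyde (as formaldehyde), C=O
Why: Zirconium-catalysed syn-carboalumination of the terminal alkyne (Negishi carboalumination) puts CH3 on the internal carbon and aluminium cis to it, and hydroxymethylation of the alkenyl–aluminium bond of the ate complex with retention fixes the (E)-trisubstituted alkene.

Step 2
Reactants: 5 ethyl (R)-4-chloro-3-hydroxybutanoate
Product: 6 ethyl 2-[(2R)-oxiran-2-yl]acetate
Conditions: Ag2O (0.55 equiv), DME, 80 °C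
Reagents that add atoms: none
Why: Ring closure of the chlorohydrin to the epoxide (intramolecular Williamson reaction) under non-basic Ag2O assistance avoids β-elimination of the epoxy ester and does not touch the stereocentre.

Step 3
Reactants: 6 ethyl 2-[(2R)-oxiran-2-yl]acetate
Product: 7 ethyl (3S)-3-hydroxy-5-methylhex-5-enoate
Conditions: CH2=C(CH3)MgBr (1.5 equiv), CuI (10 mol %), THF, −40 °C; aq. NH4Cl
Reagents that add atoms: isopropenylmagnesium bromide, CC(=C)[Mg]Br
Why: Copper-catalysed Grignard opening of the terminal epoxide (SN2 at the CH2 carbon) is faster than attack on the ester at low temperature and leaves the carbinol centre untouched (its descriptor becomes S only through the priority change).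

Step 4
Reactants: 7 ethyl (3S)-3-hydroxy-5-methylhex-5-enoate; 4 (2E)-3-methylhexa-2,5-dien-1-ol
Product: 8 (2E)-3-methylhexa-2,5-dien-1-yl (3S)-3-hydroxy-5-methylhex-5-enoate
Conditions: 4 (1.3 equiv), 1,3-dichloro-1,1,3,3-tetrabutyldistannoxane (5 mol %), toluene, reflux (−EtOH)
Reagents that add atoms: none
Why: Neutral distannoxane-catalysed transesterification exchanges ethanol for the primary allylic alcohol without dehydration or retro-aldol cleavage of the β-hydroxy ester.

Step 5
Reactants: 8 (2E)-3-methylhexa-2,5-dien-1-yl (3S)-3-hydroxy-5-methylhex-5-enoate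
Product: 10 (2S,3S)-3-hydroxy-5-methyl-2-[(3S)-3-methylhexa-1,5-dien-3-yl]hex-5-enoic acid, via dilithium enolate alkoxide 9 (not isolated)
Conditions: LDA (2.3 equiv), THF, −78 °C; then 23 → 50 °C; aq. HCl
Reagents that add atoms: none
Why: Dianionic Ireland–Claisen ([3,3]-sigmatropic) rearrangement: the lithium chelate between alkoxide and enolate oxygen fixes the enolate geometry (C9 trans to the allyloxy group) and blocks one face, so the allyl terminus adds anti to the CH2 branch of the chelate ring (anti C9/C10, as in alkylations of β-hydroxy ester dianions), and the chair transition state with the (E)-alkene (allyl equatorial, methyl axial) sets the quaternary C4 relative to C10.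

Step 6
Reactants: 10 (2S,3S)-3-hydroxy-5-methyl-2-[(3S)-3-methylhexa-1,5-dien-3-yl]hex-5-enoic acid
Product: 11 methyl (2S,3S)-3-hydroxy-5-methyl-2-[(3S)-3-methylhexa-1,5-dien-3-yl]hex-5-enoate
Conditions: Me3SiCHN2, toluene–MeOH (4:1), 0 °C
Reagents that add atoms: trimethylsilyldiazomethane, C[Si](C)(C)C=[N+]=[N-]
Why: Methylation of the carboxylic acid by trimethylsilyldiazomethane is selective for the acid and leaves the secondary hydroxyl and the three alkenes untouched.

Step 7
Reactants: 11 methyl (2S,3S)-3-hydroxy-5-methyl-2-[(3S)-3-methylhexa-1,5-dien-3-yl]hex-5-enoate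
Product: 12 methyl (2S,3S)-3-[(tert-butyldimethylsilyl)oxy]-5-methyl-2-[(3S)-3-methylhexa-1,5-dien-3-yl]hex-5-enoate
Conditions: TBSOTf, 2,6-lutidine, CH2Cl2, −78 → 0 °C
Reagents that add atoms: tert-butyldimethylsilyl trifluoromethanesulfonate, CC(C)(C)[Si](C)(C)OS(=O)(=O)C(F)(F)F
Why: Silylation of the hindered secondary hydroxyl with the silyl triflate and a non-nucleophilic base gives the ether that masks C9–OH through the basic and acylating steps ahead.

Step 8
Reactants: 12 methyl (2S,3S)-3-[(tert-butyldimethylsilyl)oxy]-5-methyl-2-[(3S)-3-methylhexa-1,5-dien-3-yl]hex-5-enoate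
Product: 13 methyl (1S,2S,7S)-7-[(tert-butyldimethylsilyl)oxy]-2-ethenyl-2,5-dimethylcyclohept-4-ene-1-carboxylate
Conditions: second-generation Grubbs catalyst (5 mol %), CH2Cl2 (0.005 M), 40 °C
Reagents that add atoms: none
Why: Ring-closing olefin metathesis starts at the unhindered allyl terminus, whose carbene can only close onto the methallyl group (seven-membered ring, trisubstituted C6=C7), since closure onto the geminal vinyl group would give a cyclobutene and the vinyl group on the quaternary carbon is itself a poor initiation site.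

Step 9
Reactants: 13 methyl (1S,2S,7S)-7-[(tert-butyldimethylsilyl)oxy]-2-ethenyl-2,5-dimethylcyclohept-4-ene-1-carboxylate
Product: 14 (1S,2S,7S)-7-[(tert-butyldimethylsilyl)oxy]-2-ethenyl-2,5-dimethylcyclohept-4-ene-1-carbaldehyde
Conditions: i-Bu2AlH (1.1 equiv), CH2Cl2, −78 °C; aq. potassium sodium tartrate
Reagents that add atoms: none
Why: Partial reduction of the hindered ester with i-Bu2AlH at low temperature stops at the tetrahedral aluminium hemiacetal, which gives the aldehyde on work-up without epimerising C10.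

Step 10
Reactants: 14 (1S,2S,7S)-7-[(tert-butyldimethylsilyl)oxy]-2-ethenyl-2,5-dimethylcyclohept-4-ene-1-carbaldehyde
Product: 15 (3aS,4S,8aR)-4-[(tert-butyldimethylsilyl)oxy]-6,8a-dimethyl-2,3a,4,5,8,8a-hexahydroazulen-3(1H)-one
Conditions: [Rh(dppe)]ClO4 (5 mol %; dppe = 1,2-bis(diphenylphosphino)ethane), CH2Cl2, 23 °C
Reagents that add atoms: none
Why: Oxidative addition of the aldehyde C1–H bond to the cationic monovalent rhodium–diphosphine gives a trivalent acyl rhodium hydride, anti-Markovnikov hydrometalation of the neighbouring vinyl group (C2=C3) leads to a six-membered acyl–alkyl rhodacycle (Rh, C1, C10, C4, C3, C2), and C–C reductive elimination forms the C1–C2 bond and releases the catalyst. The closest known reaction type is the rhodium-catalysed intramolecular hydroacylation of 4-pentenals to cyclopentanones, which tolerates 3,3-disubstitution and ring-fused substrates. The five-membered ring C1–C2–C3–C4–C10 is closed in a formal 5-endo-trig sense at the vinyl group, which the metal makes feasible through the six-membered metallacycle. No new stereocentre is formed: C4, C9 and C10 come from steps 3 and 5, and because the new bond is made at C1–C2, away from both ring-fusion atoms, the trans relation of C4–CH3 and C10–H passes unchanged into the bicycle, while the neutral conditions should not epimerise C10. The step needs chemoselectivity for the vinyl group over the ring alkene C6=C7 (trisubstituted and reachable only through a seven-membered rhodacycle) and hydroacylation over decarbonylation, which the chelating diphosphine and the gem-disubstitution at C4 (Thorpe–Ingold effect) favour. Double-bond migration, the usual side reaction, is excluded because the vinyl group sits on the quaternary C4 and has no allylic hydrogen.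

Step 11
Reactants: 15 (3aS,4S,8aR)-4-[(tert-butyldimethylsilyl)oxy]-6,8a-dimethyl-2,3a,4,5,8,8a-hexahydroazulen-3(1H)-one
Product: 16 (3R,3aS,4S,8aR)-4-[(tert-butyldimethylsilyl)oxy]-6,8a-dimethyl-3-(propan-2-yl)-1,2,3,3a,4,5,8,8a-octahydroazulen-3-ol
Conditions: i-PrMgCl (3 equiv), anhydrous CeCl3 (3 equiv), THF, −78 → 0 °C; aq. NH4Cl
Reagents that add atoms: isopropylmagnesium chloride, CC(C)[Mg]Cl
Why: 1,2-Addition of the weakly basic organocerium reagent suppresses enolisation and β-hydride reduction, and the reagent should attack the cyclopentanone from the face opposite the angular C4 methyl group (1,3 to the carbonyl), which places the new hydroxyl cis to that methyl (3R).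

Step 12
Reactants: 16 (3R,3aS,4S,8aR)-4-[(tert-butyldimethylsilyl)oxy]-6,8a-dimethyl-3-(propan-2-yl)-1,2,3,3a,4,5,8,8a-octahydroazulen-3-ol; 17 4-(benzyloxy)benzoyl chloride
Product: 19 (3R,3aS,4S,8aR)-4-[(tert-butyldimethylsilyl)oxy]-6,8a-dimethyl-3-(propan-2-yl)-1,2,3,3a,4,5,8,8a-octahydroazulen-3-yl 4-(benzyloxy)benzoate, via potassium alkoxide 18 (not isolated)
Conditions: KN(SiMe3)2 (1.2 equiv), THF, −78 → 0 °C; then 17 (1.5 equiv), 0 → 23 °C
Reagents that add atoms: none
Why: O-Acylation of the potassium tertiary alkoxide by the aroyl chloride (nucleophilic acyl substitution) can only take place at the C1 oxygen because C9–OH is silylated, and the configuration at C1 is not affected.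

Step 13
Reactants: 19 (3R,3aS,4S,8aR)-4-[(tert-butyldimethylsilyl)oxy]-6,8a-dimethyl-3-(propan-2-yl)-1,2,3,3a,4,5,8,8a-octahydroazulen-3-yl 4-(benzyloxy)benzoate
Product: 20 (3R,3aS,4S,8aR)-4-hydroxy-6,8a-dimethyl-3-(propan-2-yl)-1,2,3,3a,4,5,8,8a-octahydroazulen-3-yl 4-(benzyloxy)benzoate
Conditions: HF·pyridine, pyridine, THF, 0 → 23 °C
Reagents that add atoms: none
Why: Fluoride-induced cleavage of the silyl ether under buffered, weakly acidic conditions frees C9–OH without forming an alkoxide that could start a 1,3-acyl shift from the tertiary to the secondary oxygen.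

Step 14
Reactants: 20 (3R,3aS,4S,8aR)-4-hydroxy-6,8a-dimethyl-3-(propan-2-yl)-1,2,3,3a,4,5,8,8a-octahydroazulen-3-yl 4-(benzyloxy)benzoate
Product: 21 (3R,3aS,4S,6R,7S,8aR)-6,7-epoxy-4-hydroxy-6,8a-dimethyl-3-(propan-2-yl)decahydroazulen-3-yl 4-(benzyloxy)benzoate
Conditions: VO(acac)2 (5 mol %), t-BuOOH (1.5 equiv), CH2Cl2, 0 → 23 °C
Reagents that add atoms: tert-butyl hydroperoxide, CC(C)(C)OO
Why: Vanadium-catalysed hydroxyl-directed epoxidation of the homoallylic alcohol delivers the peroxide oxygen to the C6=C7 face syn to C9–OH, which is also the face away from the angular methyl group, and thereby sets C6 and C7.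

Step 15
Reactants: 21 (3R,3aS,4S,6R,7S,8aR)-6,7-epoxy-4-hydroxy-6,8a-dimethyl-3-(propan-2-yl)decahydroazulen-3-yl 4-(benzyloxy)benzoate
Product: 22 (3R,3aS,4S,6R,7S,8aR)-6,7-epoxy-4-hydroxy-6,8a-dimethyl-3-(propan-2-yl)decahydroazulen-3-yl 4-hydroxybenzoate (CNP0264773.1)
Conditions: H2 (1 atm), Pd/C (10 %), EtOAc, 23 °C
Reagents that add atoms: none
Why: Hydrogenolysis of the benzyl aryl ether on palladium frees the phenol under neutral conditions that leave the trisubstituted epoxide, the ester and the free hydroxyl untouched.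

**Compound list**

1 | pent-1-en-4-yne | C=CCC#C | starting material
2 | dimethyl[(1E)-2-methylpenta-1,4-dien-1-yl]alumane | C=CC/C(C)=C/[Al](C)C | intermediate
3 | lithium butyl(dimethyl)[(1E)-2-methylpenta-1,4-dien-1-yl]aluminate | [Li+].C=CC/C(C)=C/[Al-](C)(C)CCCC | intermediate
4 | (2E)-3-methylhexa-2,5-dien-1-ol | C=CC/C(C)=C/CO | intermediate
5 | ethyl (R)-4-chloro-3-hydroxybutanoate | CCOC(=O)C[C@@H](O)CCl | starting material
6 | ethyl 2-[(2R)-oxiran-2-yl]acetate | CCOC(=O)C[C@@H]1CO1 | intermediate
7 | ethyl (3S)-3-hydroxy-5-methylhex-5-enoate | CCOC(=O)C[C@@H](O)CC(C)=C | intermediate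
8 | (2E)-3-methylhexa-2,5-dien-1-yl (3S)-3-hydroxy-5-methylhex-5-enoate | C=CC/C(C)=C/COC(=O)C[C@@H](O)CC(C)=C | intermediate
9 | dilithium (1E,3S)-5-methyl-1-{[(2E)-3-methylhexa-2,5-dien-1-yl]oxy}hexa-1,5-diene-1,3-diolate (chelated enolate, O–Li cis to the carbinol carbon) | [Li+].[Li+].C=CC/C(C)=C/CO/C([O-])=C/[C@@H]([O-])CC(C)=C | intermediate
10 | (2S,3S)-3-hydroxy-5-methyl-2-[(3S)-3-methylhexa-1,5-dien-3-yl]hex-5-enoic acid | C=C[C@](C)(CC=C)[C@@H]([C@@H](O)CC(C)=C)C(=O)O | intermediate
11 | methyl (2S,3S)-3-hydroxy-5-methyl-2-[(3S)-3-methylhexa-1,5-dien-3-yl]hex-5-enoate | C=C[C@](C)(CC=C)[C@@H]([C@@H](O)CC(C)=C)C(=O)OC | intermediate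
12 | methyl (2S,3S)-3-[(tert-butyldimethylsilyl)oxy]-5-methyl-2-[(3S)-3-methylhexa-1,5-dien-3-yl]hex-5-enoate | C=C[C@](C)(CC=C)[C@@H]([C@@H](O[Si](C)(C)C(C)(C)C)CC(C)=C)C(=O)OC | intermediate
13 | methyl (1S,2S,7S)-7-[(tert-butyldimethylsilyl)oxy]-2-ethenyl-2,5-dimethylcyclohept-4-ene-1-carboxylate | C=C[C@]1(C)CC=C(C)C[C@H](O[Si](C)(C)C(C)(C)C)[C@H]1C(=O)OC | intermediate
14 | (1S,2S,7S)-7-[(tert-butyldimethylsilyl)oxy]-2-ethenyl-2,5-dimethylcyclohept-4-ene-1-carbaldehyde | C=C[C@]1(C)CC=C(C)C[C@H](O[Si](C)(C)C(C)(C)C)[C@H]1C=O | intermediate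
15 | (3aS,4S,8aR)-4-[(tert-butyldimethylsilyl)oxy]-6,8a-dimethyl-2,3a,4,5,8,8a-hexahydroazulen-3(1H)-one | O=C1CC[C@]2(C)CC=C(C)C[C@H](O[Si](C)(C)C(C)(C)C)[C@H]21 | intermediate
16 | (3R,3aS,4S,8aR)-4-[(tert-butyldimethylsilyl)oxy]-6,8a-dimethyl-3-(propan-2-yl)-1,2,3,3a,4,5,8,8a-octahydroazulen-3-ol | CC(C)[C@]1(O)CC[C@]2(C)CC=C(C)C[C@H](O[Si](C)(C)C(C)(C)C)[C@H]21 | intermediate
17 | 4-(benzyloxy)benzoyl chloride | O=C(Cl)c1ccc(OCc2ccccc2)cc1 | starting material
18 | potassium (3R,3aS,4S,8aR)-4-[(tert-butyldimethylsilyl)oxy]-6,8a-dimethyl-3-(propan-2-yl)-1,2,3,3a,4,5,8,8a-octahydroazulen-3-olate | [K+].CC(C)[C@]1([O-])CC[C@]2(C)CC=C(C)C[C@H](O[Si](C)(C)C(C)(C)C)[C@H]21 | intermediate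
19 | (3R,3aS,4S,8aR)-4-[(tert-butyldimethylsilyl)oxy]-6,8a-dimethyl-3-(propan-2-yl)-1,2,3,3a,4,5,8,8a-octahydroazulen-3-yl 4-(benzyloxy)benzoate | CC(C)[C@]1(OC(=O)c2ccc(OCc3ccccc3)cc2)CC[C@]2(C)CC=C(C)C[C@H](O[Si](C)(C)C(C)(C)C)[C@H]21 | intermediate
20 | (3R,3aS,4S,8aR)-4-hydroxy-6,8a-dimethyl-3-(propan-2-yl)-1,2,3,3a,4,5,8,8a-octahydroazulen-3-yl 4-(benzyloxy)benzoate | CC(C)[C@]1(OC(=O)c2ccc(OCc3ccccc3)cc2)CC[C@]2(C)CC=C(C)C[C@H](O)[C@H]21 | intermediate
21 | (3R,3aS,4S,6R,7S,8aR)-6,7-epoxy-4-hydroxy-6,8a-dimethyl-3-(propan-2-yl)decahydroazulen-3-yl 4-(benzyloxy)benzoate (oxirane oxygen cis to the secondary hydroxyl) | CC(C)[C@]1(OC(=O)c2ccc(OCc3ccccc3)cc2)CC[C@]2(C)C[C@@H]3O[C@]3(C)C[C@H](O)[C@H]21 | intermediate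
22 | (3R,3aS,4S,6R,7S,8aR)-6,7-epoxy-4-hydroxy-6,8a-dimethyl-3-(propan-2-yl)decahydroazulen-3-yl 4-hydroxybenzoate | CC(C)[C@]1(OC(=O)c2ccc(O)cc2)CC[C@]2(C)C[C@@H]3O[C@]3(C)C[C@H](O)[C@H]21 | target

**Step count and risks**

Total step count: 15. Longest linear sequence: 14 steps (steps 2–15, from 5 to 22); step 1 and compound 17 are convergent inputs.

Steps most likely to fail:

Step 12. The C1 alkoxide is flanked by the isopropyl group and the ring-fusion carbon and may be too shielded to attack the aroyl chloride, so that the alcohol is recovered or the chloride is consumed by the silylamide. The fallback builds the ester from the carbonyl carbon outward. It sets out from 16: the potassium alkoxide 18 is trapped with the small, planar 1,1'-carbonyldiimidazole (THF, 0 → 23 °C) to give the imidazole-1-carboxylate F1. Commercial [4-(benzyloxy)phenyl]magnesium bromide (1.1 equiv, THF, −40 °C) should then displace imidazolide at the carbonyl group and give 19, where the route is rejoined; the hindered tert-alkyl ester should resist a second addition.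

Step 10. Decarbonylation of the acyl rhodium hydride, with deactivation of the catalyst as a carbonyl complex, may outrun insertion of the hindered vinyl group. The fallback closes the same C1–C2 bond with a carbon nucleophile. It sets out from methyl ester 13: chemoselective hydroboration of the vinyl group with 9-borabicyclo[3.3.1]nonane (THF, 23 °C) gives the B-alkyl borane F2, and iodinolysis (I2, NaOMe, MeOH) gives the primary iodide F3. SmI2 with catalytic Fe(acac)3 (THF, 0 → 23 °C; Barbier-type intramolecular nucleophilic acyl substitution) should then give ketone 15, where the route is rejoined.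

Step 11. Enolisation towards C10 (followed by β-elimination of the silyloxy group) or β-hydride transfer from the isopropyl reagent may compete with carbon–carbon bond formation at the hindered ketone. The fallback brings in the three carbons as an sp2 nucleophile without β-hydrogen. It sets out from 15: prop-1-en-2-ylmagnesium bromide with CeCl3 (THF, −78 °C) should give the isopropenyl carbinol F4. Hydrogenation of its 1,1-disubstituted alkene with RhCl(PPh3)3 and H2 (benzene, 23 °C), which should leave the trisubstituted ring alkene, returns to 16.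

**Further compounds**

F1 | step 12 | (3R,3aS,4S,8aR)-4-[(tert-butyldimethylsilyl)oxy]-6,8a-dimethyl-3-(propan-2-yl)-1,2,3,3a,4,5,8,8a-octahydroazulen-3-yl 1H-imidazole-1-carboxylate | CC(C)[C@]1(OC(=O)n2ccnc2)CC[C@]2(C)CC=C(C)C[C@H](O[Si](C)(C)C(C)(C)C)[C@H]21
F2 | step 10 | methyl (1S,2R,7S)-2-[2-(9-borabicyclo[3.3.1]nonan-9-yl)ethyl]-7-[(tert-butyldimethylsilyl)oxy]-2,5-dimethylcyclohept-4-ene-1-carboxylate | B1(C2CCCC1CCC2)CC[C@]1(C)CC=C(C)C[C@H](O[Si](C)(C)C(C)(C)C)[C@H]1C(=O)OC
F3 | step 10 | methyl (1S,2S,7S)-7-[(tert-butyldimethylsilyl)oxy]-2-(2-iodoethyl)-2,5-dimethylcyclohept-4-ene-1-carboxylate | ICC[C@]1(C)CC=C(C)C[C@H](O[Si](C)(C)C(C)(C)C)[C@H]1C(=O)OC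
F4 | step 11 | (3S,3aS,4S,8aR)-4-[(tert-butyldimethylsilyl)oxy]-6,8a-dimethyl-3-(prop-1-en-2-yl)-1,2,3,3a,4,5,8,8a-octahydroazulen-3-ol | C=C(C)[C@]1(O)CC[C@]2(C)CC=C(C)C[C@H](O[Si](C)(C)C(C)(C)C)[C@H]21
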